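The whole plan rests on cutting ring A, the dihydrobenzofuran made of O1', C7a', C3a', the CH2 group and the spiro carbon. The cut falls at its C3a'–CH2 and O1'–C(spiro) bonds. This exposes the spiro carbon and its CH2 neighbour as the two carbons of an exocyclic enol ether on ring B. Ring B already carries the S methine carbon and benzofuran ring C, and the partner is an ortho-quinone diazide. One dirhodium-carbenoid formal [3+2] cycloaddition joins both halves, closes ring A and builds the fully substituted spiro carbon. Rings A and B share one arene, so a single monobenzyl acylphloroglucinol serves twice: as the diazide, and as the nucleophile in a copper-catalysed asymmetric propargylic annulation.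

Key step: step 12

Ring labels: ring A is the dihydrobenzofuran with the CH2 group. Ring B is the dihydrobenzofuran with the substituted methine carbon. Ring C is the aromatic benzofuran of the side chain.

Assumption: the sense of induction in step 11 cannot be derived from first principles for this alkyl-substituted ester. The ligand enantiomer that gives the S configuration at C3 of 18 is used (the R ligand is written).

Step 1
Reactants: 1 phloroglucinol; 2 isovaleryl chloride
Product: 3 phlorisovalerophenone [3-methyl-1-(2,4,6-trihydroxyphenyl)butan-1-one]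
Conditions: AlCl3 (3 equiv), CH2Cl2–PhNO2, 40 °C; aq. HCl work-up
Reagents that add atoms: none
Why: Friedel–Crafts acylation of the threefold symmetric, highly activated arene should stop after one acyl group because the chelated ketone deactivates the ring.

Step 2
Reactants: 3 phlorisovalerophenone
Product: 4 1-[4-(benzyloxy)-2,6-dihydroxyphenyl]-3-methylbutan-1-one
Conditions: BnBr (1.0 equiv), K2CO3 (1.1 equiv), acetone, 25–40 °C
Reagents that add atoms: benzyl bromide, BrCc1ccccc1
Why: Williamson ether synthesis should select the 4-OH, which is the most acidic hydroxyl and the only one not hydrogen-bonded to the ketone.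

Step 3
Reactants: 4 monobenzyl ether
Product: 5 5-(benzyloxy)-6-diazo-3-hydroxy-2-(3-methylbutanoyl)cyclohexa-2,4-dien-1-one (ortho-quinone diazide)
Conditions: 4-acetamidobenzenesulfonyl azide (1.1 equiv), Et3N, MeCN, 0 to 25 °C, dark
Reagents that add atoms: 4-acetamidobenzenesulfonyl azide, CC(=O)Nc1ccc(cc1)S(=O)(=O)N=[N+]=[N-]
Why: In this Regitz-type diazo transfer the phenoxide of 4 reacts at carbon like a cyclic 1,3-dicarbonyl enolate (its two free ring CH positions are equivalent), and loss of the sulfonamide leaves the quinone diazide.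

Step 4
Reactants: 3 phlorisovalerophenone
Product: 6 3,5-dihydroxy-4-(3-methylbutanoyl)phenyl 4-methylbenzenesulfonate
Conditions: TsCl (1.0 equiv), K2CO3, acetone, 0 to 25 °C
Reagents that add atoms: 4-toluenesulfonyl chloride, Cc1ccc(cc1)S(=O)(=O)Cl
Why: Selective O-sulfonylation takes the non-chelated 4-OH and blocks it temporarily.

Step 5
Reactants: 6 monotosylate
Product: 7 3,5-bis(benzyloxy)-4-(3-methylbutanoyl)phenyl 4-methylbenzenesulfonate
Conditions: BnBr (2.5 equiv), K2CO3, DMF, 60 °C
Reagents that add atoms: benzyl bromide, BrCc1ccccc1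
Why: Williamson ether synthesis under forcing conditions alkylates both chelated hydroxyls, while the sulfonate survives anhydrous carbonate and damps C-benzylation.

Step 6
Reactants: 7 dibenzyl tosylate
Product: 8 1-[2,6-bis(benzyloxy)-4-hydroxyphenyl]-3-methylbutan-1-one
Conditions: KOH, MeOH–THF–H2O, 60 °C; then 1 M HCl
Reagents that add atoms: none
Why: Saponification of the aryl sulfonate (S–O cleavage) is helped by the para acyl group, and the benzyl ethers and the hindered ketone are inert.

Step 7
Reactants: 8 4-hydroxy dibenzyl ether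
Product: 9 1-[2,6-bis(benzyloxy)-4-hydroxy-3-iodophenyl]-3-methylbutan-1-one
Conditions: NIS (1.0 equiv), MeCN, 0 °C
Reagents that add atoms: N-iodosuccinimide, O=C1CCC(=O)N1I
Why: Electrophilic aromatic iodination goes ortho to the free phenol, and because both ortho positions are equivalent one equivalent should give a single monoiodide.

Step 8
Reactants: 10 3-(trimethylsilyl)prop-2-ynal; 11 propargyl bromide
Product: 12 racemic 1-(trimethylsilyl)hexa-1,5-diyn-3-ol
Conditions: Zn dust, THF, 0 to 25 °C; aq. NH4Cl
Reagents that add atoms: none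
Why: In this Barbier propargylation the allenylzinc species adds by SE2' to give the homopropargylic alcohol, and no stereocontrol is needed because the carbinol centre is erased in step 11.

Step 9
Reactants: 9 iodophenol; 12 diynol
Product: 14 racemic 1-{4,6-bis(benzyloxy)-2-[2-hydroxy-4-(trimethylsilyl)but-3-yn-1-yl]-1-benzofuran-5-yl}-3-methylbutan-1-one, via ortho-alkynylphenol 13 (not isolated)
Conditions: PdCl2(PPh3)2 (3 mol %), CuI (5 mol %), Et3N, DMF, 60 °C
Reagents that add atoms: none
Why: Sonogashira coupling at the only terminal alkyne is followed in the same pot by 5-endo-dig heteroannulation of the only free phenol, which fixes ring C with its oxygen para to the acyl group.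

Step 10
Reactants: 14 benzofuran alcohol
Product: 15 racemic pentafluorobenzoate of 14
Conditions: C6F5COCl, Et3N, DMAP (cat.), CH2Cl2, 0 °C
Reagents that add atoms: pentafluorobenzoyl chloride, O=C(Cl)c1c(F)c(F)c(F)c(F)c1F
Why: DMAP-catalysed esterification turns the alkyl-substituted propargylic alcohol into an ester with a leaving group good enough for allenylidene formation.

Step 11
Reactants: 15 propargylic ester; 4 monobenzyl ether (1.5 equiv)
Product: 18 (3S)-2-methylidene-2,3-dihydrobenzofuran (rings B and C; 4-benzyloxy; 6-hydroxy; 7-isovaleryl; 3-[(4,6-bis(benzyloxy)-5-isovalerylbenzofuran-2-yl)methyl]), via terminal alkyne ester 16 (not isolated), via propargylated phenol 17 (not isolated)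
Conditions: Cu(OAc)2·H2O (5 mol %), (R)-ketimine P,N,N ligand from 1-[2-(diphenylphosphino)phenyl]ethylamine and 2-benzoylpyridine (5.5 mol %), iPr2NEt, MeOH–THF, −10 °C
Reagents that add atoms: none
Why: In this copper-catalysed asymmetric propargylic substitution and [3+2] annulation, methanolysis of the C–Si bond gives 16, its copper acetylide loses carboxylate to a planar copper allenylidene, the chiral ligand directs C3 of 4 to one face of the γ-carbon (this sets the stereocentre, 17), and the adjacent hydroxyl adds 5-exo-dig to the alkyne to close ring B.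

Step 12
Reactants: 18 exocyclic enol ether; 5 ortho-quinone diazide (2.5 equiv)
Product: 20 (2R,3S)-tetrabenzyl spiroketal (rings A and B and C complete), via spiro epimer 19 (not isolated)
Conditions: Rh2(OAc)4 (2 mol %), CH2Cl2, 25 °C, 5 added by syringe pump; then (+)-camphorsulfonic acid (10 mol %), 0 °C, short; Et3N quench
Reagents that add atoms: none
Why: Dirhodium tetraacetate takes N2 from 5 to give an electrophilic quinoid carbenoid, the nucleophilic CH2 terminus of the enol ether of 18 attacks it to form the aryl–CH2 bond and an oxocarbenium ion at C2 of ring B, and the neighbouring, now aromatic, phenoxide oxygen collapses on that carbon. The closest known reaction type is the dirhodium-catalysed formal [3+2] cycloaddition of cyclic 2-diazo-1,3-dicarbonyl compounds and ortho-quinone diazides with enol ethers. Ring A closes last, by 5-exo-trig attack of oxygen on the C=O+ carbon, so one C–C and one C–O bond form at the CH2–C(spiro) pair in one operation. The only new stereocentre is the spiro carbon: ion-pair collapse should first favour the face anti to the C3 side chain (19), and the catalytic acid then reopens and recloses the ketal so that the existing S methine carbon decides the outcome thermodynamically, with the larger ring A CH2 (flanked by the 4'-benzyloxy edge) trans and the ring A oxygen cis to the side chain (20). Regiochemistry is secured because only the carbonyl oxygen next to the acyl-bearing carbon flanks the carbene carbon (the other neighbour is a benzyl ether), and chemoselectivity because the 1,1-disubstituted enol ether is the most nucleophilic π bond present (ring C is acyl-deactivated and the free hydroxyls are chelated to ketones). The methine carbon stays intact as long as capture of the oxocarbenium ion is faster than loss of H-3 to the aromatic benzofuran, which is why the acid stage is kept cold, short and free of base.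

Step 13
Reactants: 20 tetrabenzyl spiroketal
Product: 21 CNP0169640.1
Conditions: H2 (1 atm), Pd/C, EtOAc–EtOH, 25 °C, stopped after uptake of four equivalents
Reagents that add atoms: none
Why: Hydrogenolysis of the four aryl benzyl ethers under neutral conditions should leave the ketal (no benzylic C–O bond), the chelated aryl ketones, the benzofuran and both stereocentres untouched.

Compound list
1 | phloroglucinol | Oc1cc(O)cc(O)c1 | starting material
2 | isovaleryl chloride | CC(C)CC(=O)Cl | starting material
3 | phlorisovalerophenone | CC(C)CC(=O)c1c(O)cc(O)cc1O | intermediate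
4 | 1-[4-(benzyloxy)-2,6-dihydroxyphenyl]-3-methylbutan-1-one | CC(C)CC(=O)c1c(O)cc(OCc2ccccc2)cc1O | intermediate
5 | 5-(benzyloxy)-6-diazo-3-hydroxy-2-(3-methylbutanoyl)cyclohexa-2,4-dien-1-one | CC(C)CC(=O)C1=C(O)C=C(OCc2ccccc2)C(=[N+]=[N-])C1=O | intermediate
6 | 3,5-dihydroxy-4-(3-methylbutanoyl)phenyl 4-methylbenzenesulfonate | CC(C)CC(=O)c1c(O)cc(OS(=O)(=O)c2ccc(C)cc2)cc1O | intermediate
7 | 3,5-bis(benzyloxy)-4-(3-methylbutanoyl)phenyl 4-methylbenzenesulfonate | CC(C)CC(=O)c1c(OCc2ccccc2)cc(OS(=O)(=O)c2ccc(C)cc2)cc1OCc1ccccc1 | intermediate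
8 | 1-[2,6-bis(benzyloxy)-4-hydroxyphenyl]-3-methylbutan-1-one | CC(C)CC(=O)c1c(OCc2ccccc2)cc(O)cc1OCc1ccccc1 | intermediate
9 | 1-[2,6-bis(benzyloxy)-4-hydroxy-3-iodophenyl]-3-methylbutan-1-one | CC(C)CC(=O)c1c(OCc2ccccc2)cc(O)c(I)c1OCc1ccccc1 | intermediate
10 | 3-(trimethylsilyl)prop-2-ynal | C[Si](C)(C)C#CC=O | starting material
11 | propargyl bromide | C#CCBr | starting material
12 | racemic 1-(trimethylsilyl)hexa-1,5-diyn-3-ol | C[Si](C)(C)C#CC(O)CC#C | intermediate
13 | racemic 1-{2,6-bis(benzyloxy)-4-hydroxy-3-[4-hydroxy-6-(trimethylsilyl)hexa-1,5-diyn-1-yl]phenyl}-3-methylbutan-1-one | CC(C)CC(=O)c1c(OCc2ccccc2)cc(O)c(C#CCC(O)C#C[Si](C)(C)C)c1OCc1ccccc1 | intermediate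
14 | racemic 1-{4,6-bis(benzyloxy)-2-[2-hydroxy-4-(trimethylsilyl)but-3-yn-1-yl]-1-benzofuran-5-yl}-3-methylbutan-1-one | C[Si](C)(C)C#CC(O)Cc1cc2c(OCc3ccccc3)c(C(=O)CC(C)C)c(OCc3ccccc3)cc2o1 | intermediate
15 | racemic pentafluorobenzoate of 14 | C[Si](C)(C)C#CC(OC(=O)c1c(F)c(F)c(F)c(F)c1F)Cc1cc2c(OCc3ccccc3)c(C(=O)CC(C)C)c(OCc3ccccc3)cc2o1 | intermediate
16 | racemic desilylated ester, 1-[4,6-bis(benzyloxy)-5-(3-methylbutanoyl)-1-benzofuran-2-yl]but-3-yn-2-yl pentafluorobenzoate | C#CC(OC(=O)c1c(F)c(F)c(F)c(F)c1F)Cc1cc2c(OCc3ccccc3)c(C(=O)CC(C)C)c(OCc3ccccc3)cc2o1 | intermediate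
17 | (R)-1-[4-(benzyloxy)-3-{1-[4,6-bis(benzyloxy)-5-(3-methylbutanoyl)-1-benzofuran-2-yl]but-3-yn-2-yl}-2,6-dihydroxyphenyl]-3-methylbutan-1-one | CC(C)CC(=O)c1c(O)cc(OCc2ccccc2)c([C@@H](C#C)Cc2cc3c(OCc4ccccc4)c(C(=O)CC(C)C)c(OCc4ccccc4)cc3o2)c1O | intermediate
18 | (3S)-1-[4-(benzyloxy)-3-{[4,6-bis(benzyloxy)-5-(3-methylbutanoyl)-1-benzofuran-2-yl]methyl}-6-hydroxy-2-methylidene-2,3-dihydro-1-benzofuran-7-yl]-3-methylbutan-1-one | C=C1Oc2c(C(=O)CC(C)C)c(O)cc(OCc3ccccc3)c2[C@@H]1Cc1cc2c(OCc3ccccc3)c(C(=O)CC(C)C)c(OCc3ccccc3)cc2o1 | intermediate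
19 | (2S,3S) spiro epimer of 20 (ring A oxygen trans to the side chain) | CC(C)CC(=O)c1c(O)cc(OCc3ccccc3)c2c1O[C@@]1(C2)Oc2c(C(=O)CC(C)C)c(O)cc(OCc3ccccc3)c2[C@@H]1Cc1cc2c(OCc3ccccc3)c(C(=O)CC(C)C)c(OCc3ccccc3)cc2o1 | intermediate
20 | (2R,3S)-4,4'-bis(benzyloxy)-3-{[4,6-bis(benzyloxy)-5-(3-methylbutanoyl)-1-benzofuran-2-yl]methyl}-6,6'-dihydroxy-7,7'-bis(3-methylbutanoyl)-3H,3'H-2,2'-spirobi[1-benzofuran] (ring A oxygen cis to the side chain) | CC(C)CC(=O)c1c(O)cc(OCc3ccccc3)c2c1O[C@]1(C2)Oc2c(C(=O)CC(C)C)c(O)cc(OCc3ccccc3)c2[C@@H]1Cc1cc2c(OCc3ccccc3)c(C(=O)CC(C)C)c(OCc3ccccc3)cc2o1 | intermediate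
21 | CNP0169640.1, (2R,3S)-3-{[4,6-dihydroxy-5-(3-methylbutanoyl)-1-benzofuran-2-yl]methyl}-4,4',6,6'-tetrahydroxy-7,7'-bis(3-methylbutanoyl)-3H,3'H-2,2'-spirobi[1-benzofuran] | CC(C)CC(=O)c1c(O)cc(O)c2c1O[C@]1(C2)Oc2c(C(=O)CC(C)C)c(O)cc(O)c2[C@@H]1Cc1cc2c(O)c(C(=O)CC(C)C)c(O)cc2o1 | target

Total step count: 13. Longest linear sequence: 10 steps (1, 4, 5, 6, 7, 9, 10, 11, 12, 13).

Steps most likely to fail

**Step 12.**
- The carbenoid may decay before it meets 18, by attack on its own benzyl arene or by O–H insertion.
- The exocyclic double bond may drift into ring B with aromatisation and loss of the stereocentre.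
- The acid stage may equilibrate the spiro carbon incompletely, or may leak through proton loss from the oxocarbenium ion.

The fallback sets out from 18 and 4 and comes back at 20. It replaces the carbenoid by an oxidative radical-polar [3+2] cycloaddition of the enolic acylphloroglucinol 4 itself, as known for cyclic 1,3-dicarbonyl compounds with exocyclic enol ethers. The oxidant is Ag2CO3 on Celite in MeCN at 60–80 °C, or (NH4)2Ce(NO3)6 with NaHCO3 in MeCN at 0 °C. One-electron oxidation of 4 gives a carbon radical that adds to the CH2 terminus. A second oxidation gives the same oxocarbenium ion, which closes to 19 and 20, and the same acid equilibration follows. The symmetry of 4 keeps the regiochemistry unambiguous, and no new compound is made.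

**Step 11.**
- Base-induced elimination of the ester across the benzofuranyl-activated CH2 group may compete.
- Allenylidene formation from the alkyl-substituted ester may be slow.
- O-attack of the phenoxide and weak facial discrimination are also possible.

The fallback sets out from 4 and comes back at 18, through 17, which is isolated here. It builds the stereocentre by iminium catalysis instead of propargylic substitution.
- Wittig reaction of commercial 3-(triisopropylsilyl)prop-2-ynal with (triphenylphosphoranylidene)acetaldehyde gives (E)-5-(triisopropylsilyl)pent-2-en-4-ynal F1.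
- Compound 4 adds to F1 under α,α-diphenylprolinol trimethylsilyl ether and benzoic acid (catalyst enantiomer chosen for S). This is a Friedel–Crafts conjugate addition followed by hemiacetal closure, and it gives the (4S)-chroman-2-ol F2.
- Ohira–Bestmann homologation of the lactol (K2CO3, MeOH) gives the (S)-diyne phenol F3.
- Sonogashira coupling and heteroannulation with 9, under the conditions of step 9, builds ring C and gives the (S)-silyl alkyne F4.
- Bu4NF buffered with AcOH removes the silyl group to give 17, and CuI with Et3N closes ring B 5-exo-dig to 18.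

**Step 3.** Diazo transfer to a phenol-type nucleophile may stall at the triazene stage or divert into azo coupling, and the diazide may decompose on isolation. The fallback sets out from 4 and comes back at 20. Compound 4 is treated with PhI(OAc)2 and KOH in MeOH at 0 °C, as for cyclic 1,3-diketones, to give the phenyliodonium ylide F5. This ylide replaces 5 in the cycloaddition with 18 under Rh2(OAc)4 or Cu(acac)2 catalysis, followed by the same acid equilibration.

Further compounds
F0 | step 12 | none | none
F1 | step 11 | (E)-5-(triisopropylsilyl)pent-2-en-4-ynal | CC(C)[Si](C#C/C=C/C=O)(C(C)C)C(C)C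
F2 | step 11 | (4S)-1-{5-(benzyloxy)-2,7-dihydroxy-4-[(triisopropylsilyl)ethynyl]chroman-8-yl}-3-methylbutan-1-one (anomer mixture) | CC(C)CC(=O)c1c(O)cc(OCc2ccccc2)c2c1OC(O)C[C@@H]2C#C[Si](C(C)C)(C(C)C)C(C)C
F3 | step 11 | (S)-1-{4-(benzyloxy)-2,6-dihydroxy-3-[1-(triisopropylsilyl)hexa-1,5-diyn-3-yl]phenyl}-3-methylbutan-1-one | CC(C)CC(=O)c1c(O)cc(OCc2ccccc2)c([C@@H](C#C[Si](C(C)C)(C(C)C)C(C)C)CC#C)c1O
F4 | step 11 | (S)-triisopropylsilyl derivative of 17 | CC(C)CC(=O)c1c(O)cc(OCc2ccccc2)c([C@@H](C#C[Si](C(C)C)(C(C)C)C(C)C)Cc2cc3c(OCc4ccccc4)c(C(=O)CC(C)C)c(OCc4ccccc4)cc3o2)c1O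
F5 | step 3 | 3-(benzyloxy)-5-hydroxy-6-(3-methylbutanoyl)-2-(phenyliodonio)phenolate | CC(C)CC(=O)c1c(O)cc(OCc2ccccc2)c([I+]c2ccccc2)c1[O-]
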